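**Assumption (one line):** locants C1–C11 in the names are longipinane locants (C1 = ketone carbon, C2 = CH2, C3 = CH–CH3, C4/C5/C10/C11 = cyclobutane, C6 = CMe2, C7–C9 = ester-bearing carbons), and pig liver esterase is taken to give the (R)-half-ester of 1, as documented for this substrate.

## Retrosynthetic overview

1. Target ⇐ 7,8,9-triol: the three angelate esters go on last, then the C1 ketone is freed from its silyl ether.
2. Triol ⇐ cycloheptene (C8=C9) by dihydroxylation anti to C7–OH; the seven-membered carbocycle ⇐ ring-closing metathesis.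
3. C5–C6 bond ⇐ temporary seven-membered lactone (SmI2 Reformatsky onto the cyclobutanone from the C9 side), then radical removal of the C5 oxygen.
4. Cyclobutane and six-membered ring together ⇐ intramolecular keteniminium–alkene [2+2] of an acyclic amide, giving a bicyclo[3.1.1]heptan-6-one.
5. Acyclic chain ⇐ dimethyl 3-methylglutarate (esterase desymmetrisation sets C3) plus an E-vinyl iodide from propargyl alcohol. Ring order: four- and six-membered rings in one step, temporary lactone, then the seven-membered carbocycle.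

## Route

Step 1
Reactants: 1 dimethyl 3-methylpentanedioate
Product: 2 (3R)-5-methoxy-3-methyl-5-oxopentanoic acid
Conditions: pig liver esterase (a carboxylesterase, serine hydrolase class), 0.1 M phosphate buffer pH 7/MeOH 4:1, −10 °C, pH-stat with 1 M NaOH; then HCl to pH 2
Reagents that add atoms: water (O)
Why: Enzymatic desymmetrisation of a prochiral diester: the esterase hydrolyses only one enantiotopic ester arm, which sets C3 (R) by asymmetric catalysis, and cold aqueous methanol raises the selectivity.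

Step 2
Reactants: 2 (3R)-5-methoxy-3-methyl-5-oxopentanoic acid
Product: 3 methyl (3S)-5-chloro-3-methyl-5-oxopentanoate (same spatial arrangement as 2; the descriptor changes only by CIP priority)
Conditions: (COCl)2, DMF (cat.), CH2Cl2, 0 °C → rt; evaporate
Reagents that add atoms: oxalyl chloride (ClC(=O)C(=O)Cl)
Why: Vilsmeier-type acid chloride formation leaves the methyl ester and the non-epimerisable β-stereocentre untouched.

Step 3
Reactants: 4 prop-2-yn-1-ol
Product: 6 (2E)-3-iodo-2-methylprop-2-en-1-ol, via alkenylalane 5 (not isolated)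
Conditions: Me3Al (3 equiv), Cp2ZrCl2 (0.25 equiv), CH2Cl2, 0 °C → rt; then I2, THF, −30 → 0 °C
Reagents that add atoms: trimethylaluminium (C[Al](C)C); iodine (II)
Why: Zirconocene-catalysed syn-carboalumination of the terminal alkyne (Negishi carboalumination) puts CH3 on the internal carbon cis to aluminium, and iodinolysis with retention gives only the E-iodide.

Step 4
Reactants: 6 (2E)-3-iodo-2-methylprop-2-en-1-ol
Product: 7 tert-butyl{[(2E)-3-iodo-2-methylprop-2-en-1-yl]oxy}dimethylsilane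
Conditions: TBSCl, imidazole, DMF, rt
Reagents that add atoms: tert-butyldimethylsilyl chloride (CC(C)(C)[Si](C)(C)Cl)
Why: Standard silylation of a primary alcohol gives an ether stable to the organometallic steps that follow.

Step 5
Reactants: 7 tert-butyl{[(2E)-3-iodo-2-methylprop-2-en-1-yl]oxy}dimethylsilane; 3 methyl (3S)-5-chloro-3-methyl-5-oxopentanoate
Product: 10 methyl (3R,6E)-8-[(tert-butyldimethylsilyl)oxy]-3,7-dimethyl-5-oxooct-6-enoate, via alkenyllithium 8 (not isolated), via alkenylzinc chloride 9 (not isolated)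
Conditions: 7, t-BuLi (2.1 equiv), Et2O, −78 °C; ZnCl2 (1.1 equiv), THF, −78 → 0 °C; then 3, Pd(PPh3)4 (5 mol %), THF, 0 °C → rt
Reagents that add atoms: none
Why: Negishi acylation: iodine–lithium exchange and transmetallation give an alkenylzinc that couples with the acid chloride under palladium catalysis with retention of the E geometry, and the organozinc does not touch the methyl ester.

Step 6
Reactants: 10 methyl (3R,6E)-8-[(tert-butyldimethylsilyl)oxy]-3,7-dimethyl-5-oxooct-6-enoate
Product: 11 methyl (3R,5S,6E)-8-[(tert-butyldimethylsilyl)oxy]-5-hydroxy-3,7-dimethyloct-6-enoate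
Conditions: (R)-2-methyl-CBS-oxazaborolidine (0.15 equiv), catecholborane (1.5 equiv), toluene, −78 °C; then MeOH, aq. NaOH
Reagents that add atoms: none
Why: Corey–Bakshi–Shibata reduction: the alkenyl arm acts as the large group on the oxazaborolidine–borane complex, so the (R)-catalyst gives the 5S allylic alcohol under reagent control, the remote C3 centre having no influence.

Step 7
Reactants: 11 methyl (3R,5S,6E)-8-[(tert-butyldimethylsilyl)oxy]-5-hydroxy-3,7-dimethyloct-6-enoate
Product: 12 methyl (3R,5S,6E)-8-[(tert-butyldimethylsilyl)oxy]-3,7-dimethyl-5-[(triisopropylsilyl)oxy]oct-6-enoate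
Conditions: TIPSOTf, 2,6-lutidine, CH2Cl2, −78 → 0 °C
Reagents that add atoms: triisopropylsilyl triflate (CC(C)[Si](C(C)C)(C(C)C)OS(=O)(=O)C(F)(F)F)
Why: Silyl triflate silylation gives a bulky ether that survives to the end of the route and is a poor nucleophile toward the activated amide of step 9.

Step 8
Reactants: 12 methyl (3R,5S,6E)-8-[(tert-butyldimethylsilyl)oxy]-3,7-dimethyl-5-[(triisopropylsilyl)oxy]oct-6-enoate
Product: 13 (3R,5S,6E)-8-[(tert-butyldimethylsilyl)oxy]-3,7-dimethyl-1-(pyrrolidin-1-yl)-5-[(triisopropylsilyl)oxy]oct-6-en-1-one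
Conditions: pyrrolidine (3 equiv), Me3Al (3 equiv), toluene, 0 → 60 °C; aq. potassium sodium tartrate work-up
Reagents that add atoms: pyrrolidine (C1CCNC1)
Why: Aluminium amide aminolysis of the ester (Weinreb-type amidation) gives the tertiary amide needed for keteniminium formation without touching silyl ethers or stereocentres.

Step 9
Reactants: 13 (3R,5S,6E)-8-[(tert-butyldimethylsilyl)oxy]-3,7-dimethyl-1-(pyrrolidin-1-yl)-5-[(triisopropylsilyl)oxy]oct-6-en-1-one
Product: 16 7-{[(tert-butyldimethylsilyl)oxy]methyl}-4,7-dimethyl-2-[(triisopropylsilyl)oxy]bicyclo[3.1.1]heptan-6-one, via keteniminium triflate 14 (not isolated), via cyclobutaniminium triflate 15 (not isolated)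
Conditions: Tf2O (1.2 equiv), 2,6-di-tert-butyl-4-methylpyridine (1.3 equiv), ClCH2CH2Cl (0.01 M), 0 → 80 °C; then aq. NaHCO3, 60 °C
Reagents that add atoms: water (O)
Why: Intramolecular keteniminium–alkene [2+2] (Ghosez type): the electrophilic carbon (future C5) bonds to the less substituted alkene carbon (C11) and the ring closes at the cation-stabilising C10, which gives the bridged bicyclo[3.1.1] skeleton; the E-alkene puts the C10 methyl over the three-carbon bridge, and the C3 methyl and C1 silyloxy groups take the uncrowded positions on the side of the carbonyl bridge, which fixes C4, C10 and C11 relative to C3.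

Step 10
Reactants: 16 7-{[(tert-butyldimethylsilyl)oxy]methyl}-4,7-dimethyl-2-[(triisopropylsilyl)oxy]bicyclo[3.1.1]heptan-6-one
Product: 17 7-(hydroxymethyl)-4,7-dimethyl-2-[(triisopropylsilyl)oxy]bicyclo[3.1.1]heptan-6-one
Conditions: HF·pyridine, pyridine/THF, 0 °C
Reagents that add atoms: none
Why: Selective desilylation: fluoride cleaves the unhindered primary tert-butyldimethylsilyl ether much faster than the hindered secondary triisopropylsilyl ether.

Step 11
Reactants: 17 7-(hydroxymethyl)-4,7-dimethyl-2-[(triisopropylsilyl)oxy]bicyclo[3.1.1]heptan-6-one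
Product: 18 {4,7-dimethyl-6-oxo-2-[(triisopropylsilyl)oxy]bicyclo[3.1.1]heptan-7-yl}methyl 2-bromo-2-methylpropanoate
Conditions: BrC(CH3)2COBr (1.3 equiv), pyridine, DMAP (cat.), CH2Cl2, 0 °C
Reagents that add atoms: 2-bromo-2-methylpropanoyl bromide (CC(C)(Br)C(=O)Br)
Why: Acylation of the primary alcohol hangs the α-bromo ester from C9, that is from the face of the cyclobutane anti to the three-carbon bridge.

Step 12
Reactants: 18 {4,7-dimethyl-6-oxo-2-[(triisopropylsilyl)oxy]bicyclo[3.1.1]heptan-7-yl}methyl 2-bromo-2-methylpropanoate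
Product: 21 5-[(methoxyoxalyl)oxy]-1-[(triisopropylsilyl)oxy]-8-oxalongipinan-7-one, via samarium enolate 19 (not isolated), via samarium alkoxide 20 (not isolated)
Conditions: SmI2 (2.2 equiv), THF, −78 °C; then ClCOCO2Me (1.5 equiv), −78 → 0 °C
Reagents that add atoms: methyl chlorooxoacetate (COC(=O)C(=O)Cl)
Why: Samarium diiodide Reformatsky reaction: the enolate forms regiospecifically at C6 and, being tethered through C9, can only add to the anti face of the strained cyclobutanone, which sets C5 with C6 anti; acylating the samarium alkoxide in the flask avoids retro-aldol and the difficult acylation of the free hindered alcohol.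

Step 13
Reactants: 21 5-[(methoxyoxalyl)oxy]-1-[(triisopropylsilyl)oxy]-8-oxalongipinan-7-one
Product: 22 1-[(triisopropylsilyl)oxy]-8-oxalongipinan-7-one
Conditions: Bu3SnH (2 equiv), AIBN (0.2 equiv), toluene, 110 °C
Reagents that add atoms: none
Why: Radical deoxygenation of a tertiary alkyl methyl oxalate with tin hydride (Barton-type): the C5 radical is held in the lactone-bridged cage, so hydrogen can only be delivered to the open position syn to the three-carbon bridge, which gives the C5–H configuration of the target.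

Step 14
Reactants: 22 1-[(triisopropylsilyl)oxy]-8-oxalongipinan-7-one
Product: 23 2-{7-(hydroxymethyl)-4,7-dimethyl-2-[(triisopropylsilyl)oxy]bicyclo[3.1.1]heptan-6-yl}-N-methoxy-N,2-dimethylpropanamide
Conditions: MeNH(OMe)·HCl (3 equiv), i-PrMgCl (6 equiv), THF, −20 → 0 °C
Reagents that add atoms: N,O-dimethylhydroxylamine hydrochloride (CNOC.Cl)
Why: Weinreb aminolysis of the lactone with the magnesium amide opens the temporary ring to a ketone precursor at C7 and frees the C9 alcohol.

Step 15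
Reactants: 23 2-{7-(hydroxymethyl)-4,7-dimethyl-2-[(triisopropylsilyl)oxy]bicyclo[3.1.1]heptan-6-yl}-N-methoxy-N,2-dimethylpropanamide
Product: 24 2-{7-formyl-4,7-dimethyl-2-[(triisopropylsilyl)oxy]bicyclo[3.1.1]heptan-6-yl}-N-methoxy-N,2-dimethylpropanamide
Conditions: Dess–Martin periodinane, NaHCO3, CH2Cl2, rt
Reagents that add atoms: none
Why: Dess–Martin oxidation of a primary alcohol gives an aldehyde on a quaternary carbon that cannot enolise or epimerise.

Step 16
Reactants: 24 2-{7-formyl-4,7-dimethyl-2-[(triisopropylsilyl)oxy]bicyclo[3.1.1]heptan-6-yl}-N-methoxy-N,2-dimethylpropanamide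
Product: 25 2-{7-ethenyl-4,7-dimethyl-2-[(triisopropylsilyl)oxy]bicyclo[3.1.1]heptan-6-yl}-N-methoxy-N,2-dimethylpropanamide
Conditions: Ph3PCH3Br, KN(SiMe3)2, THF, 0 °C → rt
Reagents that add atoms: methyltriphenylphosphonium bromide (C[P+](c1ccccc1)(c1ccccc1)c1ccccc1.[Br-])
Why: Wittig methylenation with the small unstabilised ylide works on hindered aldehydes and leaves the Weinreb amide alone.

Step 17
Reactants: 25 2-{7-ethenyl-4,7-dimethyl-2-[(triisopropylsilyl)oxy]bicyclo[3.1.1]heptan-6-yl}-N-methoxy-N,2-dimethylpropanamide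
Product: 26 4-{7-ethenyl-4,7-dimethyl-2-[(triisopropylsilyl)oxy]bicyclo[3.1.1]heptan-6-yl}-4-methyl-1-(trimethylsilyl)pent-1-yn-3-one
Conditions: HC≡CSiMe3, n-BuLi, THF, −78 °C; then 25, −78 → 0 °C; 1 M HCl quench
Reagents that add atoms: ethynyltrimethylsilane (C#C[Si](C)(C)C)
Why: Weinreb ketone synthesis: the small acetylide adds once to the hindered amide and the chelated tetrahedral intermediate holds until work-up.

Step 18
Reactants: 26 4-{7-ethenyl-4,7-dimethyl-2-[(triisopropylsilyl)oxy]bicyclo[3.1.1]heptan-6-yl}-4-methyl-1-(trimethylsilyl)pent-1-yn-3-one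
Product: 27 4-{7-ethenyl-4,7-dimethyl-2-[(triisopropylsilyl)oxy]bicyclo[3.1.1]heptan-6-yl}-4-methyl-1-(trimethylsilyl)pent-1-yn-3-ol (carbinol configured as C7 of the target)
Conditions: RuCl(p-cymene)[(S,S)-TsDPEN] (2 mol %), KOH (2 mol %), i-PrOH, rt
Reagents that add atoms: none
Why: Noyori asymmetric transfer hydrogenation of an α,β-acetylenic ketone: the (S,S)-catalyst distinguishes the alkynyl from the tertiary alkyl group and sets C7 under catalyst control, which is needed because the two faces of this part of the cage are nearly equivalent.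

Step 19
Reactants: 27 4-{7-ethenyl-4,7-dimethyl-2-[(triisopropylsilyl)oxy]bicyclo[3.1.1]heptan-6-yl}-4-methyl-1-(trimethylsilyl)pent-1-yn-3-ol
Product: 28 4-{7-ethenyl-4,7-dimethyl-2-[(triisopropylsilyl)oxy]bicyclo[3.1.1]heptan-6-yl}-4-methylpent-1-yn-3-ol
Conditions: K2CO3 (0.2 equiv), MeOH, rt
Reagents that add atoms: none
Why: Base-catalysed methanolysis removes the alkynylsilane only; both silyl ethers on oxygen are stable.

Step 20
Reactants: 28 4-{7-ethenyl-4,7-dimethyl-2-[(triisopropylsilyl)oxy]bicyclo[3.1.1]heptan-6-yl}-4-methylpent-1-yn-3-ol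
Product: 29 4-{7-ethenyl-4,7-dimethyl-2-[(triisopropylsilyl)oxy]bicyclo[3.1.1]heptan-6-yl}-4-methylpent-1-en-3-ol
Conditions: H2 (1 atm), Pd/CaCO3 poisoned with Pb(OAc)2 (Lindlar catalyst), quinoline, EtOAc, rt
Reagents that add atoms: none
Why: Lindlar semihydrogenation stops at the alkene because the alkyne binds the poisoned palladium far more strongly than the existing vinyl group.

Step 21
Reactants: 29 4-{7-ethenyl-4,7-dimethyl-2-[(triisopropylsilyl)oxy]bicyclo[3.1.1]heptan-6-yl}-4-methylpent-1-en-3-ol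
Product: 30 1-[(triisopropylsilyl)oxy]longipin-8-en-7-ol
Conditions: second-generation Hoveyda–Grubbs catalyst (5 mol %), toluene (0.005 M), 80 °C
Reagents that add atoms: none
Why: Ring-closing metathesis: the two vinyl groups are held side by side on the same face of the cyclobutane, so the seven-membered ring closes to the cis-alkene with loss of ethene.

Step 22
Reactants: 30 1-[(triisopropylsilyl)oxy]longipin-8-en-7-ol
Product: 31 1-[(triisopropylsilyl)oxy]longipinane-7,8,9-triol
Conditions: OsO4 (5 mol %), NMO (2 equiv), acetone/H2O 4:1, rt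
Reagents that add atoms: N-methylmorpholine N-oxide (C[N+]1([O-])CCOCC1); water (O)
Why: Upjohn dihydroxylation: osmium tetroxide adds syn to the ring alkene on the face anti to the allylic C7 hydroxyl (Kishi's empirical rule), which sets C8 and C9 cis to each other and trans to C7–O.

Step 23
Reactants: 31 1-[(triisopropylsilyl)oxy]longipinane-7,8,9-triol
Product: 32 1-[(triisopropylsilyl)oxy]longipinane-7,8,9-triyl tris[(2Z)-2-methylbut-2-enoate]
Conditions: angelic acid (9 equiv), 2,4,6-trichlorobenzoyl chloride (9 equiv), Et3N (10 equiv), toluene, rt, 2 h; then 31, 80 °C, 48 h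
Reagents that add atoms: angelic acid (C/C=C(/C)C(=O)O)
Why: Yamaguchi-type esterification through the 2,4,6-trichlorobenzoyl mixed anhydride acylates hindered secondary alcohols without a nucleophilic catalyst, which avoids Z-to-E isomerisation of the angelate.

Step 24
Reactants: 32 1-[(triisopropylsilyl)oxy]longipinane-7,8,9-triyl tris[(2Z)-2-methylbut-2-enoate]
Product: 33 1-hydroxylongipinane-7,8,9-triyl tris[(2Z)-2-methylbut-2-enoate]
Conditions: HF·pyridine, THF, 0 °C → rt
Reagents that add atoms: none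
Why: Fluoride desilylation under mildly acidic, non-basic conditions leaves the three enoate esters in place and unisomerised.

Step 25
Reactants: 33 1-hydroxylongipinane-7,8,9-triyl tris[(2Z)-2-methylbut-2-enoate]
Product: 34 1-oxolongipinane-7,8,9-triyl tris[(2Z)-2-methylbut-2-enoate] (CNP0138097.1)
Conditions: Dess–Martin periodinane, NaHCO3, CH2Cl2, rt
Reagents that add atoms: none
Why: Buffered Dess–Martin oxidation gives the C1 ketone, and the adjacent C11 is a bridgehead so nothing can epimerise.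

## Compound list

1 | dimethyl 3-methylpentanedioate | COC(=O)CC(C)CC(=O)OC | starting material
2 | (3R)-5-methoxy-3-methyl-5-oxopentanoic acid | COC(=O)C[C@H](C)CC(=O)O | intermediate
3 | methyl (3S)-5-chloro-3-methyl-5-oxopentanoate | COC(=O)C[C@H](C)CC(=O)Cl | intermediate
4 | prop-2-yn-1-ol | C#CCO | starting material
5 | alkenylalane, (E)-Me2Al–CH=C(CH3)–CH2–O–AlMe2 | C[Al](C)/C=C(\C)CO[Al](C)C | intermediate
6 | (2E)-3-iodo-2-methylprop-2-en-1-ol | I/C=C(\C)CO | intermediate
7 | tert-butyl{[(2E)-3-iodo-2-methylprop-2-en-1-yl]oxy}dimethylsilane | I/C=C(\C)CO[Si](C)(C)C(C)(C)C | intermediate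
8 | alkenyllithium from 7 (E) | [Li]/C=C(\C)CO[Si](C)(C)C(C)(C)C | intermediate
9 | alkenylzinc chloride from 8 (E) | Cl[Zn]/C=C(\C)CO[Si](C)(C)C(C)(C)C | intermediate
10 | methyl (3R,6E)-8-[(tert-butyldimethylsilyl)oxy]-3,7-dimethyl-5-oxooct-6-enoate | COC(=O)C[C@H](C)CC(=O)/C=C(\C)CO[Si](C)(C)C(C)(C)C | intermediate
11 | methyl (3R,5S,6E)-8-[(tert-butyldimethylsilyl)oxy]-5-hydroxy-3,7-dimethyloct-6-enoate | COC(=O)C[C@H](C)C[C@H](O)/C=C(\C)CO[Si](C)(C)C(C)(C)C | intermediate
12 | methyl (3R,5S,6E)-8-[(tert-butyldimethylsilyl)oxy]-3,7-dimethyl-5-[(triisopropylsilyl)oxy]oct-6-enoate | COC(=O)C[C@H](C)C[C@H](O[Si](C(C)C)(C(C)C)C(C)C)/C=C(\C)CO[Si](C)(C)C(C)(C)C | intermediate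
13 | (3R,5S,6E)-8-[(tert-butyldimethylsilyl)oxy]-3,7-dimethyl-1-(pyrrolidin-1-yl)-5-[(triisopropylsilyl)oxy]oct-6-en-1-one | O=C(C[C@H](C)C[C@H](O[Si](C(C)C)(C(C)C)C(C)C)/C=C(\C)CO[Si](C)(C)C(C)(C)C)N1CCCC1 | intermediate
14 | keteniminium triflate from 13 (RCH=C=N+ pyrrolidinium) | C(=C=[N+]1CCCC1)[C@H](C)C[C@H](O[Si](C(C)C)(C(C)C)C(C)C)/C=C(\C)CO[Si](C)(C)C(C)(C)C.[O-]S(=O)(=O)C(F)(F)F | intermediate
15 | cyclobutaniminium triflate (pyrrolidinium ylidene at the future C5) | C1(=[N+]2CCCC2)[C@@H]3[C@H](C)C[C@H](O[Si](C(C)C)(C(C)C)C(C)C)[C@H]1[C@]3(C)CO[Si](C)(C)C(C)(C)C.[O-]S(=O)(=O)C(F)(F)F | intermediate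
16 | 7-{[(tert-butyldimethylsilyl)oxy]methyl}-4,7-dimethyl-2-[(triisopropylsilyl)oxy]bicyclo[3.1.1]heptan-6-one; 2-O and 4-CH3 on the side of the carbonyl bridge, 7-CH3 over the three-carbon bridge, 7-CH2O anti; absolute configuration as in the SMILES | O=C1[C@@H]2[C@H](C)C[C@H](O[Si](C(C)C)(C(C)C)C(C)C)[C@H]1[C@]2(C)CO[Si](C)(C)C(C)(C)C | intermediate
17 | 7-(hydroxymethyl) analogue of 16 | O=C1[C@@H]2[C@H](C)C[C@H](O[Si](C(C)C)(C(C)C)C(C)C)[C@H]1[C@]2(C)CO | intermediate
18 | 2-bromo-2-methylpropanoate ester of 17 | O=C1[C@@H]2[C@H](C)C[C@H](O[Si](C(C)C)(C(C)C)C(C)C)[C@H]1[C@]2(C)COC(=O)C(C)(C)Br | intermediate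
19 | samarium enolate of 18 (O–SmI2 ketene acetal) | O=C1[C@@H]2[C@H](C)C[C@H](O[Si](C(C)C)(C(C)C)C(C)C)[C@H]1[C@]2(C)COC(O[Sm](I)I)=C(C)C | intermediate
20 | samarium alkoxide of 5-hydroxy-1-[(triisopropylsilyl)oxy]-8-oxalongipinan-7-one (5-O syn to the three-carbon bridge, C6 anti) | O=C1C(C)(C)[C@@]2(O[Sm](I)I)[C@@H]3[C@H](C)C[C@H](O[Si](C(C)C)(C(C)C)C(C)C)[C@H]2[C@]3(C)CO1 | intermediate
21 | 5-[(methoxyoxalyl)oxy]-1-[(triisopropylsilyl)oxy]-8-oxalongipinan-7-one | O=C1C(C)(C)[C@@]2(OC(=O)C(=O)OC)[C@@H]3[C@H](C)C[C@H](O[Si](C(C)C)(C(C)C)C(C)C)[C@H]2[C@]3(C)CO1 | intermediate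
22 | 1-[(triisopropylsilyl)oxy]-8-oxalongipinan-7-one (C3, C4, C5, C10, C11 as in the target) | O=C1C(C)(C)[C@H]2[C@@H]3[C@H](C)C[C@H](O[Si](C(C)C)(C(C)C)C(C)C)[C@H]2[C@]3(C)CO1 | intermediate
23 | 2-{7-(hydroxymethyl)-4,7-dimethyl-2-[(triisopropylsilyl)oxy]bicyclo[3.1.1]heptan-6-yl}-N-methoxy-N,2-dimethylpropanamide | CON(C)C(=O)C(C)(C)[C@H]1[C@@H]2[C@H](C)C[C@H](O[Si](C(C)C)(C(C)C)C(C)C)[C@H]1[C@]2(C)CO | intermediate
24 | 7-formyl analogue of 23 | CON(C)C(=O)C(C)(C)[C@H]1[C@@H]2[C@H](C)C[C@H](O[Si](C(C)C)(C(C)C)C(C)C)[C@H]1[C@]2(C)C=O | intermediate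
25 | 7-ethenyl analogue of 23 | CON(C)C(=O)C(C)(C)[C@H]1[C@@H]2[C@H](C)C[C@H](O[Si](C(C)C)(C(C)C)C(C)C)[C@H]1[C@]2(C)C=C | intermediate
26 | 4-{7-ethenyl-4,7-dimethyl-2-[(triisopropylsilyl)oxy]bicyclo[3.1.1]heptan-6-yl}-4-methyl-1-(trimethylsilyl)pent-1-yn-3-one | C[Si](C)(C)C#CC(=O)C(C)(C)[C@H]1[C@@H]2[C@H](C)C[C@H](O[Si](C(C)C)(C(C)C)C(C)C)[C@H]1[C@]2(C)C=C | intermediate
27 | propargylic alcohol from 26 (carbinol = C7 of the target) | C[Si](C)(C)C#C[C@@H](O)C(C)(C)[C@H]1[C@@H]2[C@H](C)C[C@H](O[Si](C(C)C)(C(C)C)C(C)C)[C@H]1[C@]2(C)C=C | intermediate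
28 | terminal alkyne from 27 | C#C[C@@H](O)C(C)(C)[C@H]1[C@@H]2[C@H](C)C[C@H](O[Si](C(C)C)(C(C)C)C(C)C)[C@H]1[C@]2(C)C=C | intermediate
29 | diene: 4-{7-ethenyl-4,7-dimethyl-2-[(triisopropylsilyl)oxy]bicyclo[3.1.1]heptan-6-yl}-4-methylpent-1-en-3-ol | C=C[C@@H](O)C(C)(C)[C@H]1[C@@H]2[C@H](C)C[C@H](O[Si](C(C)C)(C(C)C)C(C)C)[C@H]1[C@]2(C)C=C | intermediate
30 | 1-[(triisopropylsilyl)oxy]longipin-8-en-7-ol | C1=C[C@@H](O)C(C)(C)[C@H]2[C@@H]3[C@H](C)C[C@H](O[Si](C(C)C)(C(C)C)C(C)C)[C@H]2[C@@]31C | intermediate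
31 | 1-[(triisopropylsilyl)oxy]longipinane-7,8,9-triol (8-OH and 9-OH cis, 7-OH trans to them) | O[C@@H]1[C@@H](O)C(C)(C)[C@H]2[C@@H]3[C@H](C)C[C@H](O[Si](C(C)C)(C(C)C)C(C)C)[C@H]2[C@]3(C)[C@@H]1O | intermediate
32 | 1-[(triisopropylsilyl)oxy]longipinane-7,8,9-triyl tris[(2Z)-2-methylbut-2-enoate] | C/C=C(/C)C(=O)O[C@@H]1[C@@H](OC(=O)/C(C)=C\C)C(C)(C)[C@H]2[C@@H]3[C@H](C)C[C@H](O[Si](C(C)C)(C(C)C)C(C)C)[C@H]2[C@]3(C)[C@@H]1OC(=O)/C(C)=C\C | intermediate
33 | 1-hydroxylongipinane-7,8,9-triyl tris[(2Z)-2-methylbut-2-enoate] | C/C=C(/C)C(=O)O[C@@H]1[C@@H](OC(=O)/C(C)=C\C)C(C)(C)[C@H]2[C@@H]3[C@H](C)C[C@H](O)[C@H]2[C@]3(C)[C@@H]1OC(=O)/C(C)=C\C | intermediate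
34 | 1-oxolongipinane-7,8,9-triyl tris[(2Z)-2-methylbut-2-enoate] (CNP0138097.1) | C/C=C(/C)C(=O)O[C@@H]1[C@@H](OC(=O)/C(C)=C\C)C(C)(C)[C@H]2[C@@H]3[C@H](C)CC(=O)[C@H]2[C@]3(C)[C@@H]1OC(=O)/C(C)=C\C | target

## Totals and risk

Total step count: 25.
Longest linear sequence: 23 steps (steps 1, 2 and 5–25 from 1; the branch from 4, steps 3–25, is equally long).

The three steps most likely to fail:

**Step 9 (keteniminium [2+2]).** The alkene carries allylic oxygen on both sides, so it is a weak nucleophile, and the cationic pathway could lose alkene geometry or attack a silyl ether. The fallback sets out from ester 12 and comes back at cyclobutanone 16. LiOH in THF/H2O gives carboxylic acid F1. 1-Chloro-N,N,2-trimethylprop-1-en-1-amine in CH2Cl2 converts it under neutral conditions into acid chloride F2. Slow addition of F2 to Et3N in toluene at 110 °C under high dilution generates aldoketene F3, which closes by the thermal, concerted ketene–alkene [2+2] to give 16 directly. This replaces the stepwise cationic cycloaddition by a neutral one, with no triflic species and no iminium hydrolysis.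

**Step 13 (removal of the tertiary C5 oxygen).** The tin-hydride chain may be slow on this crowded oxalate, or the C5 radical may fragment at 110 °C. The fallback sets out from oxalate 21 and comes back at lactone 22. One equivalent of CsOH in THF/H2O at 0 °C cleaves only the unhindered methyl ester of the oxalate and gives caesium oxalate F4. Blue-light irradiation at room temperature with [Ir(dF(CF3)ppy)2(dtbbpy)]PF6 (1 mol %), thiophenol (20 mol %) and water in DME/DMF oxidises the carboxylate and expels two molecules of CO2. The same cage-bound C5 radical then takes hydrogen from the thiol at the only open position. This is an oxidative photoredox decarboxylation in place of a reductive tin chain.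

**Step 23 (triple angeloylation).** Three hindered secondary alcohols must be acylated, and forcing conditions can isomerise angelate to tiglate. The fallback sets out from triol 31 and comes back at triester 32. DCC/DMAP coupling with 2-[bis(2,2,2-trifluoroethoxy)phosphoryl]propanoic acid in CH2Cl2 gives tris(phosphonopropionate) F5, a saturated acyl donor with no alkene to isomerise. KN(SiMe3)2 with 18-crown-6 in THF at −78 °C and acetaldehyde then builds the three Z-double bonds on the esters in place by Still–Gennari olefination. The (Z)-2-methylbut-2-enoate geometry is therefore set by the olefination, not carried through an esterification.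

## Further compounds

F1 | step 9 | (3R,5S,6E)-8-[(tert-butyldimethylsilyl)oxy]-3,7-dimethyl-5-[(triisopropylsilyl)oxy]oct-6-enoic acid | OC(=O)C[C@H](C)C[C@H](O[Si](C(C)C)(C(C)C)C(C)C)/C=C(\C)CO[Si](C)(C)C(C)(C)C
F2 | step 9 | acid chloride of F1 | ClC(=O)C[C@H](C)C[C@H](O[Si](C(C)C)(C(C)C)C(C)C)/C=C(\C)CO[Si](C)(C)C(C)(C)C
F3 | step 9 | aldoketene from F2 | O=C=C[C@H](C)C[C@H](O[Si](C(C)C)(C(C)C)C(C)C)/C=C(\C)CO[Si](C)(C)C(C)(C)C
F4 | step 13 | caesium oxalate half-ester of the C5 alcohol (carboxylate salt of 21) | O=C1C(C)(C)[C@@]2(OC(=O)C(=O)[O-])[C@@H]3[C@H](C)C[C@H](O[Si](C(C)C)(C(C)C)C(C)C)[C@H]2[C@]3(C)CO1.[Cs+]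
F5 | step 23 | 1-[(triisopropylsilyl)oxy]longipinane-7,8,9-triyl tris{2-[bis(2,2,2-trifluoroethoxy)phosphoryl]propanoate} (mixture of epimers at the three phosphonate-bearing carbons) | CC(C(=O)O[C@@H]1[C@@H](OC(=O)C(C)P(=O)(OCC(F)(F)F)OCC(F)(F)F)C(C)(C)[C@H]2[C@@H]3[C@H](C)C[C@H](O[Si](C(C)C)(C(C)C)C(C)C)[C@H]2[C@]3(C)[C@@H]1OC(=O)C(C)P(=O)(OCC(F)(F)F)OCC(F)(F)F)P(=O)(OCC(F)(F)F)OCC(F)(F)F
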